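The slowness of both earlier runs was what I reckoned from: in ochre, at 50.0 s, 97% of the free monomer still stood.

in all of them: pre-initiator 17 mM
- amber: free monomer 0.12 M; run made earlier
- ochre: free monomer 0.19 M; run made earlier
- flask: free monomer 0.25 M; time 2.0 min

- amber (time / s: monomer in chains / %, free monomer / %): 10.0: 0, 101; 20.0: 1, 99; 30.0: 0, 99; 50.0: 3, 96; 80.0: 12, 86
- ochre (time / s: monomer in chains / %, free monomer / %): 10.0: 0, 99; 20.0: 0, 99; 30.0: 1, 99; 50.0: 4, 97; 80.0: 15, 82

(standard deviation of a reading: 1.5 percentage points)

- average number of monomer units in a chain (chains begun, living or dead) at 2.0 min
- part of the free monomer that has reacted at 2.0 min

- the average divides the monomer in chains by the number of chains begun, living and dead together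
- on the list of suspects stand: free monomer + living end -> monomer in chains + living end; free monomer + initiator -> living end + monomer in chains; pre-initiator -> initiator
- the earlier runs do not show the number of chains; that part of a forecast is a guess

If pre-initiator feeds initiator at a steady pace and free monomer stays near its charge, initiator grows with time and living ends with c(free monomer) times time squared. The logarithm of the free monomer left then falls with c(free monomer) times time cubed, which is the induction period of a chain reaction. I scaled this cube rule from the ochre reading at 80.0 s, 82% left, with its scatter, since ochre's charge lies closer to the flask's.

For the flask this gave 1.85 min as the cube half-time, the time by which the rule has half of the charged free monomer reacted. The rule gave 58.6% reacted at 2.0 min. But the ratio of that time to the cube half-time is 1.08, just past one, and beyond one the rule's free monomer "near its charge" no longer stands. So I expected c below 58.6%, and how far below I could not reckon. The earlier runs do not show the number of chains, so I reckoned no dp.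

The forecast gave c = 45% and dp = 20, noting “Chain number is otherwise unmeasured”.

The flask gave c = 46.7% and dp = 37.4, a longer chain than forecast.

    free monomer + living end → monomer in chains + living end, rate k1*[living end]*[free monomer] (k = 3.70 /M/s)
    free monomer + initiator → living end + monomer in chains (k = 0.0150 /M/s)
    pre-initiator → initiator (k = 0.0180 /s)

Past the cube half-time of 1.85 min, at 2.0 min, the flask still held 53.3% free monomer, where the rule said 41.4%. The half-life of pre-initiator, 0.64 min, is shorter than that time, and 12% of its charge remained, less than the share of free monomer left. For a neighbour flask, like this one but with 0.10 M of free monomer, the cube half-time becomes 2.51 min, later than 2.0 min, and the rule gives 29.6% reacted. That flask gave 25.5%.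

The earlier runs and the new flask are simulated from invented constants; scatter was added.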